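The data were generated by integration for an exercise; scatter was added.

Every substrate molecule charged stays in the flask as substrate, as a form carrying one reagent, or as bis adduct. Every reagent molecule stays unbound, sits in a one-reagent form, or is one of the pair in bis adduct. Subtracting the two balances removes the one-reagent forms:

[bis adduct] = reagent charged − substrate charged + [substrate] − [unbound reagent]

| flask | substrate | reagent | temperature | remark | time |
|---|---|---|---|---|---|
| eta | 0.25 M | 0.45 M | 55 °C | run made earlier |  |
| gamma | 0.25 M | 0.63 M | 70 °C | run made earlier |  |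
| zeta | 0.25 M | 0.99 M | 55 °C | run made earlier |  |
| teal | 0.25 M | 0.450 M (fed, over 2.5 d) |  | the addition at 30 °C, then warmed to 70 °C; the feed brings no volume worth counting | 6.0 d |
| green | 0.25 M | 0.450 M | 70 °C | everything together at the start | 6.0 d |
| red | 0.25 M (in portions, 5, over 2.5 d) | 0.450 M | 70 °C | first portion at the start, last at 2.5 d | 6.0 d |
| violet | 0.25 M | 0.450 M |  | everything together at the start at 30 °C, warmed to 70 °C at 2.5 d | 6.0 d |
| amber | 0.25 M (fed, over 2.5 d) | 0.450 M | 70 °C | all else is in the flask from the start; the feed brings no volume worth counting | 6.0 d |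

| run | time / d | bis adduct / % | mono adduct / % | substrate / % |
|---|---|---|---|---|
| eta | 0.833 | 3 | 13 | 72 |
| eta | 2.50 | 6 | 20 | 47 |
| eta | 4.00 | 10 | 25 | 37 |
| eta | 6.00 | 16 | 26 | 28 |
| eta | 10.0 | 26 | 27 | 16 |
| eta | 12.0 | 30 | 24 | 13 |
| gamma | 0.333 | 3 | 21 | 58 |
| gamma | 0.833 | 14 | 26 | 35 |
| gamma | 1.67 | 21 | 29 | 19 |
| gamma | 2.50 | 30 | 32 | 12 |
| gamma | 4.00 | 42 | 22 | 6 |
| gamma | 5.00 | 52 | 23 | 3 |
| zeta | 0.833 | 7 | 21 | 51 |
| zeta | 1.25 | 11 | 23 | 40 |
| zeta | 2.00 | 17 | 27 | 24 |
| zeta | 4.00 | 32 | 21 | 9 |
| zeta | 6.00 | 48 | 16 | 4 |
| zeta | 10.0 | 67 | 10 | 2 |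

(readings scatter by 1.5 percentage points)

* which flask leads in amount of bis adduct, in percent of the substrate charged ("all alike" within 1.5 percentage points) (teal / green / red / violet / amber / all alike)
* how much bis adduct is there at the end, in percent of the substrate charged: teal
* how much bis adduct is there at the end, in percent of the substrate charged: green
* how much bis adduct is there at the end, in percent of the substrate charged: red
* how much bis adduct is there at the end, in percent of the substrate charged: violet
* how much bis adduct is there at the end, in percent of the substrate charged: amber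



The columns do not close. In zeta they leave 32.0% unread at 2.00 d and 21.0% at 10.0 d, so we count the unread part as a one-reagent form on its way to bis adduct.

Teal, green, red, violet and amber share 0.25 M substrate and 0.450 M reagent. Full conversion to bis adduct needs 0.500 M, more than the charge, so reagent is the limiting reagent. With substrate and unbound reagent both gone, the line leaves the end yield 80.0%, reagent charged less substrate charged, per substrate charged.

That says where the flasks are heading, and the readings say how far off they stay. Eta, with these charges at 55 °C, reads 30% at 12.0 d, less than the end yield. Gamma, hotter and with more reagent, reads 52% at 5.00 d. So we rank the flasks by mean days at 70 °C with the substrate in, taking the days at 30 °C as lost: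

green 6.0 d; red and amber 4.75 d; teal and violet 3.50 d

Our order is green, then red and amber together, then teal and violet together.

The forecast gives green the lead, with teal 23%, green 35%, red 30%, violet 24% and amber 29%, and notes “Reagent is limiting (1.8 equiv), so the tail is slow.”

The flasks give green 34.3%, more than red at 28.7% and amber at 28.3%, with violet 23.3% and teal 23.0% lower still, which is our order.

    reagent + other mono adduct → bis adduct (k = 0.0342 M⁻¹ h⁻¹, Ea = 94.0 kJ mol⁻¹)
    substrate + reagent → mono adduct (k = 0.0828 M⁻¹ h⁻¹, Ea = 91.0 kJ mol⁻¹)
    reagent ⇌ dormant form (K = 1.07, k = 0.0736 h⁻¹, Ea = 124 kJ mol⁻¹, ΔH = 60.0 kJ mol⁻¹)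
    reagent + mono adduct → bis adduct (k = 0.0553 M⁻¹ h⁻¹, Ea = 73.0 kJ mol⁻¹)
    substrate + reagent → other mono adduct (k = 0.0728 M⁻¹ h⁻¹, Ea = 80.0 kJ mol⁻¹)
    (constants at 70 °C)

Green at 6.00 d stands 46 percentage points under its end yield. The line accounts for that, per substrate charged, with unbound reagent counted as free reagent plus dormant form:

80.0% + 8.51% substrate − 25.2% free reagent − 29.0% dormant form = 34.3%

The neighbour is teal with 0.42 M substrate, and its end yield, the value with substrate and unbound reagent both gone, is 7.14%. Per its own substrate charged, the line reads:

7.14% + 28.4% substrate − 9.39% free reagent − 12.4% dormant form = 13.8%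

At 6.00 d that neighbour already holds 13.8% bis adduct, more than that value, with 28.4% substrate still in the flask.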